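## Analysis of the target

Compound 24 joins two 2-(2-phenylethyl)-4-pyranone bicycles through one ether oxygen: unit A is an aromatic chromone (7-methoxy, ether oxygen on C6) and unit B is a 5,6,7,8-tetrahydrochromone with an oxygen on every sp3 carbon of its carbocycle. The four stereocentres C5–C8 of unit B are contiguous; the C5, C7 and C8 oxygens lie on one face and the C6 oxygen on the other (5,6-trans, 6,7-trans, 7,8-cis; 5S,6R,7S,8S), with the aryl ether on C8 and free hydroxyls on C5–C7. C5 and C8 are both attached to the pyranone double bond C4a=C8a, so C5–O can ionise with help from O1 and C8–H is a vinylogous α-proton; loss of two of the four oxygens leads towards an aromatic ring, which makes the carbocycle intolerant of strong acid and of enolate chemistry. 4-Pyranones are also opened by nucleophilic amines and reduced under forcing hydrogenation. The difficulties are therefore four contiguous oxygenated stereocentres, a hindered secondary alkyl aryl ether of defined configuration at C8, a pyranone fused to this ring without passing through a β-alkoxy ketone enolate, and two similar pyranones on different rings. The deciding feature is the cis pair of oxygens on C7 and C8 directly next to the sp2 carbon C8a. This is the pattern of the cis-dihydrodiol of bromobenzene (1), in which the bromine-bearing carbon is C8a, C8 is the proximal and C7 the distal carbinol, and the other diene carbons are C4a, C5 and C6. A leaving group on C8a of a C8a=C4a double bond is what is needed to grow the pyranone atoms O1, C2, C3 and C4 across that bond.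

## Retrosynthetic reasoning

**24 to 23.** The three O–Si bonds are cut last. Silyl ethers are chosen for C5–C7 because they come off with buffered fluoride, which avoids both the base that would deprotonate C8–H and the acid that would ionise C5–O.

**23 to 19 and 20.** The pyranone of unit A is cut at O1–C2, C3–C4 and C4–C4a, giving iodophenol 19, alkyne 20 and a one-carbon carbonyl unit for a carbonylative coupling. Building unit A late keeps the aryl group on the C8 oxygen small and robust through the early steps. Iodophenol 19 goes back to phenol 18 (C–I bond, ortho to the hydroxyl and para to the methoxy group) and 18 to benzyl ether 17 (O–benzyl bond).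

**17 to 11 and 14 (key disconnection).** The pyranone of unit B is cut at C4–C4a and O1–C8a. Both bonds are made in one operation between enamine 11, whose nucleophilic carbon is C4a and whose electrophilic carbon after acylation is C8a, and the acylketene stored in 14. Cutting here means the ring is grown on a neutral enamine; no carbanion is ever placed at C4a, next to the C5 oxygen. The forward reaction must acylate C4a, close the oxygen onto C8a and expel the amine.

**11 to 10.** The C8a–N bond is cut to the alkenyl bromide 10. A metal-catalysed amination puts nitrogen on the carbon that carried bromine and leaves the double bond where it was, so the regiochemistry of the annulation is decided by the position of the original C–Br bond and not by an enolisation.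

**10 to 8.** Two O–Si bonds are cut to diol 9, and the C5–O bond of 9 is cut to vinyl epoxide 8. Opening at the allylic carbon with inversion gives the 5,6-trans relationship; the epoxide oxygen becomes the C6 oxygen.

**8 to 4.** The benzyl group is removed to formate 6. The formyloxy C–O bond and both epoxide C–O bonds of 6 are traced to a single peracid oxidation of diene aldehyde 4: epoxidation of C5=C6 anti to the C7 and C8 substituents, and oxygen insertion between the aryl ring and the formyl group.

**4 to 2 and 3.** The ether is cut on the aryl side (O–aryl bond), not on the C8 side. The C8–O bond of the diol is never broken, so C8 keeps its configuration, which a substitution at C8 could not deliver from a cis diol without a double inversion. The formyl group of 3 serves twice: it activates the fluoride for substitution and it is the latent oxygen that becomes O1 of unit A. Transfer of an electron-rich aryl group to this hindered dienol by hypervalent iodine or oxidative copper chemistry was judged less dependable than addition–elimination on an activated fluoroarene.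

**2 to 1, and 14 to 12 and 13.** The silyl group on the distal C7 oxygen is removed to give 1; steric differentiation of the two hydroxyls is what allows the C8 oxygen alone to be arylated. The acyl Meldrum's acid 14 is cut at the exocyclic C–C bond to 12 and 13.

## Alternatives that were turned down

**Alternative 1:** The carbocycle is disconnected at C4a–C5, with the pyranone oxygen to be attached later at C8a. In the forward direction an open-chain ynone aldehyde (C5 aldehyde, benzyl ethers on C6 and C7, the finished unit A already on the C8 oxygen) is treated with an iodide-delivering magnesium Lewis acid. Iodide adds to C8a, and the resulting allenolate carbon C4a attacks the aldehyde to close the six-membered ring, giving the β-iodo enone A1. Unmasking of the ketal and addition–elimination of the diketone enol oxygen at C8a would then close the pyranone.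
- For: unit A is carried in complete, so no late carbonylative annulation is needed, and C6–C8 come from a pentose. On convergence this plan is stronger than the chosen one.
- Against: C5 is created in the C–C bond-forming step and must come out trans to C6 under chelation and ring-conformation effects that cannot be predicted with confidence. The open-chain aldehyde has α- and β-alkoxy groups (epimerisation at C6, β-elimination). The hindered C8 ether must still be made, now with the bulky chromone phenol on an acyclic polyol. The benzyl ethers have to be hydrogenolysed at the end beside two pyranones and an allylic aryl ether.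
- Comparison: the chosen route sets C5 by a stereospecific epoxide opening and needs no sugar manipulation.

**Alternative 2:** Both pyranones are disconnected at C2–C3 and O1–C2, leading to a core that carries two acetyl groups (an ortho-hydroxyaryl methyl ketone for unit A and a 2-acetyl ketone at C4a/C8a for unit B). In the forward direction excess strong amide base would form the polyanion, both methyl carbons would be acylated by a simple ester of 3-phenylpropanoic acid, and acid would cyclodehydrate both arms to A2.
- For: both rings and both side chains arise in one operation. On end-game step economy this is the strongest of the four plans.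
- Against: in unit B the diketone enolate carbon C4a has the C5 oxygen as a β-leaving group, and C8–H is α to the C8a carbonyl with the C7 oxygen β to it. Epimerisation at C8 and two E1cB eliminations, each driving towards an aromatic ring, are built into the substrate. The acidic ring closure also threatens C5–O. The core itself, a carbocycle with four stereocentres and a C4a acyl group, has no shorter preparation than the whole chosen route.
- Comparison: the chosen strategy uses a neutral enamine at C4a and never generates a carbanion at C4a or C8.

**Alternative 3:** The carbocycle is disconnected at C8a–C4a and the pyranone is hidden in an isoxazole. In the forward direction a hexose-derived chain carrying a C8a aldoxime and a C4a≡C4 alkyne is oxidised with hypochlorite to the nitrile oxide, which adds to the tethered alkyne and gives the isoxazole-fused carbocycle A3. N–O cleavage, oxidation of the side-chain carbinol and cyclisation with loss of ammonia would follow.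
- For: the trans, trans, cis pattern of C5–C8 is that of C2–C5 of D-glucose A4, so all four stereocentres are bought and none is made, and the tether makes the cycloaddition regiospecific. On stereochemical certainty this plan is stronger than the chosen one, which relies on the facial selectivity of one epoxidation.
- Against: every oxygen of the hexose must be differentiated, the C8 ether again has to be formed with the bulky chromone phenol, the alkyne arm carries a stereocentre that is later destroyed, and at least four operations separate A3 from the pyranone before three benzyl ethers are hydrogenolysed next to two pyranones. The step count would be roughly double.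
- Comparison: the chosen strategy reaches the pyranone in one step from the enamine and needs only two substrate-controlled steps for stereochemistry.

Key step: step 9

Assumption: diol 1 is taken as a purchasable chiral-pool compound. In every intermediate the carbocycle carbons are given their unit B locants (C4a, C5–C8, C8a), "upper face" means the face carrying the C7 and C8 oxygens, and TBS stands for tert-butyldimethylsilyl.

## Route

Step 1
Reactants: 1 (1S,2S)-3-bromocyclohexa-3,5-diene-1,2-diol
Product: 2 (1S,6S)-2-bromo-6-(TBS-oxy)cyclohexa-2,4-dien-1-ol (C7 silyl ether; C8 hydroxyl free)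
Conditions: TBSCl (1.05 equiv), imidazole, DMF, −10 °C
Reagents that add atoms: tert-butyldimethylsilyl chloride, CC(C)(C)[Si](C)(C)Cl
Why: Sterically controlled mono-silylation of a halo cis-dihydrodiol; the hydroxyl next to the bromine-bearing carbon is shielded by the halogen, so the bulky silyl chloride should react at the distal C7 hydroxyl, and no stereocentre is touched.

Step 2
Reactants: 2 (1S,6S)-2-bromo-6-(TBS-oxy)cyclohexa-2,4-dien-1-ol; 3 4-fluoro-3-methoxybenzaldehyde
Product: 4 4-{[(1S,6S)-2-bromo-6-(TBS-oxy)cyclohexa-2,4-dien-1-yl]oxy}-3-methoxybenzaldehyde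
Conditions: NaH (1.05 equiv), DMF, −20 °C; then 3, −20 → 0 °C
Reagents that add atoms: none
Why: Nucleophilic aromatic substitution (addition–elimination) of the C8 alkoxide on the fluoride para to the formyl group; the O–aryl bond is formed and the C8–O bond is untouched, so C8 keeps its configuration. One equivalent of base and low temperature are meant to limit silyl migration and elimination.

Step 3
Reactants: 4 4-{[(1S,6S)-2-bromo-6-(TBS-oxy)cyclohexa-2,4-dien-1-yl]oxy}-3-methoxybenzaldehyde
Product: 6 4-{[3-bromo-5-(TBS-oxy)-7-oxabicyclo[4.1.0]hept-2-en-4-yl]oxy}-3-methoxyphenyl formate (C5,C6-epoxide with the oxirane oxygen on the lower face), via epoxy aldehyde 5 (not isolated)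
Conditions: mCPBA (3 equiv), NaHCO3, CH2Cl2, 0 °C → rt
Reagents that add atoms: 3-chloroperoxybenzoic acid, OOC(=O)c1cccc(Cl)c1
Why: Prilezhaev epoxidation of the electron-richer C5=C6 bond (C8a=C4a is deactivated by bromine) should occur anti to the C7 silyloxy and C8 aryloxy groups, which places the future C6 oxygen trans to C7. The same peracid converts the electron-rich aryl aldehyde into the aryl formate by Baeyer–Villiger (Dakin-type) aryl migration.

Step 4
Reactants: 6 epoxy aryl formate
Product: 8 4-[4-(benzyloxy)-2-methoxyphenoxy]-3-bromo-5-(TBS-oxy)-7-oxabicyclo[4.1.0]hept-2-ene (oxirane oxygen on the lower face), via epoxy phenol 7 (not isolated)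
Conditions: K2CO3, MeOH, 0 °C; evaporation; BnBr, K2CO3, DMF, rt
Reagents that add atoms: benzyl bromide, BrCc1ccccc1
Why: Transesterification removes the formate under conditions that leave the epoxide alone, and the phenoxide is benzylated by Williamson etherification; this oxygen, para to the C8 ether and meta to the methoxy group, is the future O1 of unit A.

Step 5
Reactants: 8 epoxy benzyl ether
Product: 9 5-[4-(benzyloxy)-2-methoxyphenoxy]-4-bromo-6-(TBS-oxy)cyclohex-3-ene-1,2-diol (C5 hydroxyl on the upper face, C6 hydroxyl on the lower face)
Conditions: KOH, DMSO/H2O, 70 °C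
Reagents that add atoms: water (delivered as hydroxide), O
Why: SN2 opening of the vinyl epoxide by hydroxide at the allylic, less hindered C5 (C6 is shielded by the C7 silyloxy group) proceeds with inversion, so the C5 hydroxyl is trans to C6 and cis to C7. Silyl migration or loss here is harmless because step 6 silylates every free hydroxyl.

Step 6
Reactants: 9 trans-diol
Product: 10 6-[4-(benzyloxy)-2-methoxyphenoxy]-1-bromo-3,4,5-tris(TBS-oxy)cyclohex-1-ene (C5, C7 and C8 oxygens on the upper face, C6 oxygen on the lower face)
Conditions: TBSOTf (3 equiv), 2,6-lutidine, CH2Cl2, 0 °C → rt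
Reagents that add atoms: tert-butyldimethylsilyl trifluoromethanesulfonate, CC(C)(C)[Si](C)(C)OS(=O)(=O)C(F)(F)F
Why: Silyl triflate with a hindered pyridine base silylates hindered secondary alcohols exhaustively and should give one uniform tris-silyl ether wherever the C7 silyl group sat after step 5.

Step 7
Reactants: 10 tris-TBS alkenyl bromide
Product: 11 4-{6-[4-(benzyloxy)-2-methoxyphenoxy]-3,4,5-tris(TBS-oxy)cyclohex-1-en-1-yl}morpholine (C8a enamine; configuration as in 10)
Conditions: Pd2(dba)3 (2.5 mol%), rac-BINAP, NaOtBu, morpholine, toluene, 85 °C; filtered under argon and used crude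
Reagents that add atoms: morpholine, C1COCCN1
Why: Palladium-catalysed amination of an alkenyl bromide with a secondary amine (Buchwald–Hartwig-type enamine synthesis) places nitrogen on C8a and leaves the double bond at C8a=C4a. β-Aryloxide elimination from the alkenylpalladium intermediate is blocked because it would give a six-membered cyclic allene.

Step 8
Reactants: 12 2,2-dimethyl-1,3-dioxane-4,6-dione (Meldrum's acid); 13 3-phenylpropanoyl chloride
Product: 14 5-(1-hydroxy-3-phenylpropylidene)-2,2-dimethyl-1,3-dioxane-4,6-dione
Conditions: pyridine (2 equiv), CH2Cl2, 0 °C → rt; dilute HCl wash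
Reagents that add atoms: none
Why: C-acylation of Meldrum's acid by an acid chloride with pyridine gives the enolised acyl derivative, a bench-stable precursor of the acylketene.

Step 9
Reactants: 11 C8a morpholine enamine; 14 5-(1-hydroxy-3-phenylpropylidene)-2,2-dimethyl-1,3-dioxane-4,6-dione
Product: 17 (5S,6R,7R,8S)-8-[4-(benzyloxy)-2-methoxyphenoxy]-5,6,7-tris(TBS-oxy)-2-(2-phenylethyl)-5,6,7,8-tetrahydro-4H-chromen-4-one, via acylketene 15 (not isolated), via morpholino aminal 16 (not isolated)
Conditions: toluene, 85 °C, slow addition of 14 (3 equiv); then AcOH (cat.), 60 °C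
Reagents that add atoms: none
Why: Heating 14 triggers a retro-hetero-Diels–Alder fragmentation that releases acetone and carbon dioxide and gives acylketene 15. The enamine carbon C4a, the only nucleophilic carbon of 11 because the former C–Br bond fixed the double bond at C8a=C4a, adds to the ketene carbonyl carbon (new C4–C4a bond) to give an iminium/dicarbonyl-enolate zwitterion. The enolate oxygen then closes onto the iminium carbon C8a (new O1–C8a bond; 6-exo-trig onto the exocyclic C=N bond, overall a formal hetero-(4+2) annulation) to give aminal 16. Loss of morpholine by E1cB elimination across C4a–C8a, assisted by the acetic acid finish, gives the 4-pyranone. The closest known reaction type is the formation of 4-pyranones, tetrahydrochromones included, from cyclic ketone enamines and diketene or thermally generated acylketenes. No stereocentre is created, and C5 and C8 are not at risk of epimerisation because no carbanion is generated at C4a or C8. The selectivity needed is C-acylation at C4a ahead of enamine protonation and ahead of expulsion of the allylic C5 silyloxy group; slow addition of 14 keeps the free acid low, and the moderate temperature and the poor leaving-group ability of a silanolate in toluene should hold back the elimination. An excess of 14 is used because the released morpholine consumes one equivalent of 15.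

Step 10
Reactants: 17 protected unit B tetrahydrochromone
Product: 18 (5S,6R,7R,8S)-8-(4-hydroxy-2-methoxyphenoxy)-5,6,7-tris(TBS-oxy)-2-(2-phenylethyl)-5,6,7,8-tetrahydro-4H-chromen-4-one
Conditions: H2 (1 atm), Pd/C, EtOAc, rt
Reagents that add atoms: none
Why: Hydrogenolysis of the unhindered primary benzyl aryl ether should be much faster than reduction of the 4-pyranone or cleavage of the secondary C8 aryl ether flanked by silyl ethers; ethyl acetate is used so that the silyl ethers are not solvolysed.

Step 11
Reactants: 18 phenol
Product: 19 (5S,6R,7R,8S)-8-(4-hydroxy-5-iodo-2-methoxyphenoxy)-5,6,7-tris(TBS-oxy)-2-(2-phenylethyl)-5,6,7,8-tetrahydro-4H-chromen-4-one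
Conditions: NIS (1.05 equiv), MeCN, 0 °C, dark
Reagents that add atoms: N-iodosuccinimide, O=C1CCC(=O)N1I
Why: Electrophilic aromatic iodination; the position ortho to the hydroxyl and para to the methoxy group is the most activated and least hindered (the other ortho position lies between two oxygen substituents), and it is the carbon that becomes C4a of unit A.

Step 12
Reactants: 19 iodophenol; 20 4-phenylbut-1-yne
Product: 23 6-{[(5S,6R,7R,8S)-5,6,7-tris(TBS-oxy)-4-oxo-2-(2-phenylethyl)-5,6,7,8-tetrahydro-4H-chromen-8-yl]oxy}-7-methoxy-2-(2-phenylethyl)-4H-chromen-4-one, via aryl ynone 21 (not isolated), via diethylamino enone 22 (not isolated)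
Conditions: PdCl2(PPh3)2 (5 mol%), CO (5 bar), Et2NH, 80 °C
Reagents that add atoms: carbon monoxide, [C-]#[O+]
Why: Carbonylative Sonogashira annulation: oxidative addition of the aryl iodide to zerovalent palladium, CO insertion and alkynylation give ynone 21. Diethylamine adds to the ynone to give β-amino enone 22, which the phenol closes by 6-endo addition–elimination with return of the amine, so the chromone and not the 5-exo aurone is expected.

Step 13
Reactants: 23 tris-silylated bis-chromone
Product: 24 6-{[(5S,6R,7S,8S)-5,6,7-trihydroxy-4-oxo-2-(2-phenylethyl)-5,6,7,8-tetrahydro-4H-chromen-8-yl]oxy}-7-methoxy-2-(2-phenylethyl)-4H-chromen-4-one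
Conditions: HF·pyridine, pyridine, THF, 0 °C → rt
Reagents that add atoms: none
Why: Buffered fluoride cleaves the three secondary silyl ethers without the base that could deprotonate C8–H or the strong acid that could ionise C5–O; the configuration is unchanged (the C7 descriptor changes from R to S only because the substituent priorities change).

## Compound list

1 | (1S,2S)-3-bromocyclohexa-3,5-diene-1,2-diol | O[C@@H]1C(Br)=CC=C[C@@H]1O | starting material
2 | (1S,6S)-2-bromo-6-(TBS-oxy)cyclohexa-2,4-dien-1-ol | O[C@@H]1C(Br)=CC=C[C@@H]1O[Si](C)(C)C(C)(C)C | intermediate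
3 | 4-fluoro-3-methoxybenzaldehyde | COc1cc(C=O)ccc1F | starting material
4 | 4-{[(1S,6S)-2-bromo-6-(TBS-oxy)cyclohexa-2,4-dien-1-yl]oxy}-3-methoxybenzaldehyde | COc1cc(C=O)ccc1O[C@@H]1C(Br)=CC=C[C@@H]1O[Si](C)(C)C(C)(C)C | intermediate
5 | epoxy aldehyde (C5,C6-epoxide of 4, oxirane oxygen on the lower face) | COc1cc(C=O)ccc1O[C@@H]1C(Br)=C[C@H]2O[C@H]2[C@@H]1O[Si](C)(C)C(C)(C)C | intermediate (not isolated)
6 | epoxy aryl formate | COc1cc(OC=O)ccc1O[C@@H]1C(Br)=C[C@H]2O[C@H]2[C@@H]1O[Si](C)(C)C(C)(C)C | intermediate
7 | epoxy phenol | COc1cc(O)ccc1O[C@@H]1C(Br)=C[C@H]2O[C@H]2[C@@H]1O[Si](C)(C)C(C)(C)C | intermediate (not isolated)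
8 | epoxy benzyl ether | COc1cc(OCc2ccccc2)ccc1O[C@@H]1C(Br)=C[C@H]2O[C@H]2[C@@H]1O[Si](C)(C)C(C)(C)C | intermediate
9 | C5,C6-trans-diol | COc1cc(OCc2ccccc2)ccc1O[C@@H]1C(Br)=C[C@H](O)[C@@H](O)[C@@H]1O[Si](C)(C)C(C)(C)C | intermediate
10 | tris-TBS alkenyl bromide | COc1cc(OCc2ccccc2)ccc1O[C@@H]1C(Br)=C[C@H](O[Si](C)(C)C(C)(C)C)[C@@H](O[Si](C)(C)C(C)(C)C)[C@@H]1O[Si](C)(C)C(C)(C)C | intermediate
11 | C8a morpholine enamine | COc1cc(OCc2ccccc2)ccc1O[C@@H]1C(N2CCOCC2)=C[C@H](O[Si](C)(C)C(C)(C)C)[C@@H](O[Si](C)(C)C(C)(C)C)[C@@H]1O[Si](C)(C)C(C)(C)C | intermediate
12 | 2,2-dimethyl-1,3-dioxane-4,6-dione (Meldrum's acid) | CC1(C)OC(=O)CC(=O)O1 | starting material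
13 | 3-phenylpropanoyl chloride | O=C(Cl)CCc1ccccc1 | starting material
14 | 5-(1-hydroxy-3-phenylpropylidene)-2,2-dimethyl-1,3-dioxane-4,6-dione | CC1(C)OC(=O)C(=C(O)CCc2ccccc2)C(=O)O1 | intermediate
15 | (3-phenylpropanoyl)ketene | O=C=CC(=O)CCc1ccccc1 | intermediate (not isolated)
16 | C8a-morpholino dihydropyranone aminal (C4a and C8a unspecified) | COc1cc(OCc2ccccc2)ccc1O[C@@H]1C2(N3CCOCC3)OC(CCc3ccccc3)=CC(=O)C2[C@H](O[Si](C)(C)C(C)(C)C)[C@@H](O[Si](C)(C)C(C)(C)C)[C@@H]1O[Si](C)(C)C(C)(C)C | intermediate (not isolated)
17 | (5S,6R,7R,8S)-8-[4-(benzyloxy)-2-methoxyphenoxy]-5,6,7-tris(TBS-oxy)-2-(2-phenylethyl)-5,6,7,8-tetrahydro-4H-chromen-4-one | COc1cc(OCc2ccccc2)ccc1O[C@@H]1c2oc(CCc3ccccc3)cc(=O)c2[C@H](O[Si](C)(C)C(C)(C)C)[C@@H](O[Si](C)(C)C(C)(C)C)[C@@H]1O[Si](C)(C)C(C)(C)C | intermediate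
18 | phenol (benzyl removed from 17) | COc1cc(O)ccc1O[C@@H]1c2oc(CCc3ccccc3)cc(=O)c2[C@H](O[Si](C)(C)C(C)(C)C)[C@@H](O[Si](C)(C)C(C)(C)C)[C@@H]1O[Si](C)(C)C(C)(C)C | intermediate
19 | iodophenol (iodine ortho to the hydroxyl, para to the methoxy group) | COc1cc(O)c(I)cc1O[C@@H]1c2oc(CCc3ccccc3)cc(=O)c2[C@H](O[Si](C)(C)C(C)(C)C)[C@@H](O[Si](C)(C)C(C)(C)C)[C@@H]1O[Si](C)(C)C(C)(C)C | intermediate
20 | 4-phenylbut-1-yne | C#CCCc1ccccc1 | starting material
21 | 2-hydroxyaryl ynone | COc1cc(O)c(C(=O)C#CCCc2ccccc2)cc1O[C@@H]1c2oc(CCc3ccccc3)cc(=O)c2[C@H](O[Si](C)(C)C(C)(C)C)[C@@H](O[Si](C)(C)C(C)(C)C)[C@@H]1O[Si](C)(C)C(C)(C)C | intermediate (not isolated)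
22 | β-(diethylamino) enone (double-bond geometry unspecified) | COc1cc(O)c(C(=O)C=C(N(CC)CC)CCc2ccccc2)cc1O[C@@H]1c2oc(CCc3ccccc3)cc(=O)c2[C@H](O[Si](C)(C)C(C)(C)C)[C@@H](O[Si](C)(C)C(C)(C)C)[C@@H]1O[Si](C)(C)C(C)(C)C | intermediate (not isolated)
23 | tris-TBS ether of the target | COc1cc2oc(CCc3ccccc3)cc(=O)c2cc1O[C@@H]1c2oc(CCc3ccccc3)cc(=O)c2[C@H](O[Si](C)(C)C(C)(C)C)[C@@H](O[Si](C)(C)C(C)(C)C)[C@@H]1O[Si](C)(C)C(C)(C)C | intermediate
24 | 6-{[(5S,6R,7S,8S)-5,6,7-trihydroxy-4-oxo-2-(2-phenylethyl)-5,6,7,8-tetrahydro-4H-chromen-8-yl]oxy}-7-methoxy-2-(2-phenylethyl)-4H-chromen-4-one | COc1cc2oc(CCc3ccccc3)cc(=O)c2cc1O[C@@H]1c2oc(CCc3ccccc3)cc(=O)c2[C@H](O)[C@@H](O)[C@@H]1O | target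

## Step count and least certain steps

Total: 13 steps (12 in the main line plus the one-step preparation of 14). Longest linear sequence: 12 steps (steps 1–7 and 9–13) from 1.

**Step 9 (key step).** The acidic acyl Meldrum's acid may transfer a proton to C4a of the enamine, so that the iminium salt is hydrolysed on work-up and no C–C bond forms. The enamine nitrogen may also push out the allylic C5 silyloxy group on heating, after which the ring aromatises. Fallback, setting out from 14 and 11 and returning at 17: 14 is heated in toluene/acetone at 80 °C so that the ketene is trapped by acetone as the neutral, isolable precursor 2,2-dimethyl-6-(2-phenylethyl)-4H-1,3-dioxin-4-one F1. F1 (3 equiv) is then heated with 11 in toluene or xylene at 110–120 °C, where cycloreversion releases the same acylketene 15 with no Brønsted acid present. The cost is a higher temperature.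

**Step 2.** Under alkoxide conditions the C7 silyl group may migrate to the C8 oxygen, followed by arylation of the wrong oxygen. Hydride transfer from the C8 carbinol carbon to the aldehyde with aromatisation of the ring, and E2 loss of the new aryloxide, are also possible, since every such path is driven by formation of a benzene ring. Fallback, setting out from 2 and returning at 4, forms the ether by double inversion at C8 with the phenol oxygen as nucleophile. Mitsunobu reaction of 2 with 4-nitrobenzoic acid (PPh3, diisopropyl azodicarboxylate, THF, 0 °C) gives the inverted ester (1R,6S)-2-bromo-6-(TBS-oxy)cyclohexa-2,4-dien-1-yl 4-nitrobenzoate F2. Methanolysis (K2CO3, MeOH, 0 °C) gives the trans alcohol (1R,6S)-2-bromo-6-(TBS-oxy)cyclohexa-2,4-dien-1-ol F3. A second Mitsunobu reaction of F3 with vanillin (4-hydroxy-3-methoxybenzaldehyde, COc1cc(C=O)ccc1O) inverts C8 again and gives 4.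

**Step 7.** Oxidative addition and C–N reductive elimination at the congested C8a may be slow, β-hydride elimination from the palladium amide may lead to protodebromination, and the enamine may hydrolyse on handling. Fallback, setting out from 10 and returning at 11, goes through the ketone. Miyaura borylation (bis(pinacolato)diboron, PdCl2(PPh3)2, PPh3, KOPh, toluene, 50 °C) gives the C8a pinacol boronate F4. Oxidation with NaBO3 in THF/H2O gives the C8a ketone F5. Condensation of F5 with morpholine and TiCl4 in toluene at 0 °C should give 11, because the less substituted enamine towards C4a is favoured over the one towards the C8 carbon bearing the aryloxy group. The price is a β-silyloxy ketone, which the main route avoids.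

**Step 12.** The phenol may close 5-exo on the ynone (aurone formation), coupling may occur without CO insertion (giving a 2-substituted benzofuran), or the secondary amine may open the unit B pyranone at the reaction temperature. Fallback, setting out from 19 and returning at 23, separates C–C bond formation from ring closure. Acetylation (Ac2O, pyridine) gives the iodoaryl acetate F6. Carbonylative Sonogashira coupling of F6 with 20 at room temperature (PdCl2(PPh3)2, Et3N, CO 1 atm, THF) gives the ynone acetate F7, in which no phenoxide is available for 5-exo closure. Brief treatment of F7 with Et2NH in EtOH at room temperature transfers the acetyl group to the amine and closes the ring through 22 to 23.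

**Step 10.** Hydrogenolysis may also cleave the C8–O aryl ether, which is allylic to the pyranone double bond, or saturate a pyranone C=C bond. Fallback, setting out from 17 and returning at 18: Lewis-acid debenzylation with BCl3 and pentamethylbenzene in CH2Cl2 at −78 °C, which removes the aryl benzyl ether without hydrogen and makes no new intermediate.

## Further compounds

F1 | step 9 | 2,2-dimethyl-6-(2-phenylethyl)-4H-1,3-dioxin-4-one | CC1(C)OC(CCc2ccccc2)=CC(=O)O1
F2 | step 2 | (1R,6S)-2-bromo-6-(TBS-oxy)cyclohexa-2,4-dien-1-yl 4-nitrobenzoate | O=C(O[C@H]1C(Br)=CC=C[C@@H]1O[Si](C)(C)C(C)(C)C)c1ccc(cc1)[N+](=O)[O-]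
F3 | step 2 | (1R,6S)-2-bromo-6-(TBS-oxy)cyclohexa-2,4-dien-1-ol | O[C@H]1C(Br)=CC=C[C@@H]1O[Si](C)(C)C(C)(C)C
F4 | step 7 | C8a pinacol boronate corresponding to 10 | COc1cc(OCc2ccccc2)ccc1O[C@@H]1C(B2OC(C)(C)C(C)(C)O2)=C[C@H](O[Si](C)(C)C(C)(C)C)[C@@H](O[Si](C)(C)C(C)(C)C)[C@@H]1O[Si](C)(C)C(C)(C)C
F5 | step 7 | C8a ketone: 2-[4-(benzyloxy)-2-methoxyphenoxy]-3,4,5-tris(TBS-oxy)cyclohexan-1-one | COc1cc(OCc2ccccc2)ccc1O[C@@H]1C(=O)C[C@H](O[Si](C)(C)C(C)(C)C)[C@@H](O[Si](C)(C)C(C)(C)C)[C@@H]1O[Si](C)(C)C(C)(C)C
F6 | step 12 | iodoaryl acetate of 19 | COc1cc(OC(C)=O)c(I)cc1O[C@@H]1c2oc(CCc3ccccc3)cc(=O)c2[C@H](O[Si](C)(C)C(C)(C)C)[C@@H](O[Si](C)(C)C(C)(C)C)[C@@H]1O[Si](C)(C)C(C)(C)C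
F7 | step 12 | ynone acetate | COc1cc(OC(C)=O)c(C(=O)C#CCCc2ccccc2)cc1O[C@@H]1c2oc(CCc3ccccc3)cc(=O)c2[C@H](O[Si](C)(C)C(C)(C)C)[C@@H](O[Si](C)(C)C(C)(C)C)[C@@H]1O[Si](C)(C)C(C)(C)C
F0 | step 10 | none | none
A1 | alternative 1 | 2-acyl-3-iodocyclohex-2-enol with C5 hydroxyl, C6 and C7 benzyl ethers, the unit A chromone ether on C8 and a dioxolane-masked 3-oxo-5-phenylpentanoyl chain | COc1cc2oc(CCc3ccccc3)cc(=O)c2cc1O[C@@H]1C(I)=C(C(=O)CC2(CCc3ccccc3)OCCO2)[C@H](O)[C@@H](OCc2ccccc2)[C@@H]1OCc1ccccc1
A2 | alternative 2 | 5,6,7-tri-O-benzyl ether of 24 | COc1cc2oc(CCc3ccccc3)cc(=O)c2cc1O[C@@H]1c2oc(CCc3ccccc3)cc(=O)c2[C@H](OCc2ccccc2)[C@@H](OCc2ccccc2)[C@@H]1OCc1ccccc1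
A3 | alternative 3 | isoxazole-fused tri-O-benzyl carbocycle bearing the unit A aryl ether and a silyloxy side chain | COc1cc2oc(CCc3ccccc3)cc(=O)c2cc1O[C@@H]1c2noc(C[C@@H](O[Si](C)(C)C(C)(C)C)CCc3ccccc3)c2[C@H](OCc2ccccc2)[C@@H](OCc2ccccc2)[C@@H]1OCc1ccccc1
A4 | alternative 3 | D-glucose (open-chain form) | C([C@H]([C@H]([C@@H]([C@H](C=O)O)O)O)O)O
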